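**Plan**

- Ring numbering: C1 carries the benzoyl group, C2 the OH, C3 and C5 the prenyl groups, C4 and C6 the OMe groups.
- Cuts: ring bonds C1–C2 and C5–C6 together (Diels–Alder/aromatization of a 1,1,3-trioxygenated diene C2–C5 with the acyl ynol ether MeO–C6≡C1–COPh). Then C3–C4 (Claisen condensation), the two ring–CH2 bonds of the prenyl groups (Johnson–Claisen) and C1–C(=O) (acetylide acylation).
- Enabling feature: the single benzene ring alternates O (C2, C4, C6) and C (C1, C3, C5) substituents, and its only free OH sits on C2 beside the acyl-bearing C1. A ketene-acetal diene (acetal carbon = C2, nucleophilic terminus = C5) and a push–pull alkyne (electrophilic C6, acyl-bearing C1) carry exactly this polarity, so the acetal carbon emerges as the chelated phenol and no later O-differentiation is needed. The chain C2–C5 with both prenyl groups is the Claisen dimer of one ester.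
- Forward: ester 5 → β-keto ester 7 → enol ether 9 → diene 11; ynone 16 in one step; the benzene ring is formed last, in one operation, with all six substituents in place.
- Stereochemistry: the target is achiral and has no stereogenic alkene; transient sp3 centres and alkene geometries are erased on the way.

Key step: step 6

Remark: alkene geometries that are erased later (enolates 6 and 8, enol ether 9, C1=C2 of 10 and 11) are drawn for the isomer expected to prevail or left open; 7 is racemic and 17 a diastereomer mixture, both without consequence.

**Step 1**
Reactants: 1 2-methylbut-3-en-2-ol; 2 trimethyl orthoacetate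
Product: 5 methyl 5-methylhex-4-enoate, via mixed orthoester 3 (not isolated), via ketene acetal 4 (not isolated)
Conditions: EtCO2H (cat.), excess 2, 115–135 °C, MeOH distilled off
Reagents that add atoms: none
Why: Johnson–Claisen rearrangement, in which acid-catalysed exchange and loss of methanol give the allyl ketene acetal, whose [3,3] shift forms the C–C bond at the unsubstituted alkene terminus and leaves the trisubstituted prenyl-type alkene.

**Step 2**
Reactants: 5 methyl 5-methylhex-4-enoate (two molecules)
Product: 7 methyl 7-methyl-2-(3-methylbut-2-en-1-yl)-3-oxooct-6-enoate (racemic), via sodium enolate 6 (not isolated)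
Conditions: NaH (0.6 equiv), MeOH (cat.), THF, reflux; then cold 1 M HCl
Reagents that add atoms: none
Why: Claisen self-condensation of an unbranched ester, driven by deprotonation of the β-keto ester formed, which makes the C3–C4 bond and places both prenyl groups 1,3 to each other (the α-stereocentre is racemic and disappears in step 3).

**Step 3**
Reactants: 7 methyl 7-methyl-2-(3-methylbut-2-en-1-yl)-3-oxooct-6-enoate
Product: 9 methyl (2E)-3-methoxy-7-methyl-2-(3-methylbut-2-en-1-yl)octa-2,6-dienoate, via potassium enolate 8 (not isolated)
Conditions: KH, THF, 0 °C; DMPU; Me2SO4, 0 °C → rt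
Reagents that add atoms: dimethyl sulfate COS(=O)(=O)OC
Why: O-alkylation of a β-keto ester enolate, in which the potassium counterion, the hard sulfate electrophile, the dipolar aprotic cosolvent and the α-substituent (C-methylation would build a quaternary centre) should direct methylation to oxygen, the solvent-separated enolate reacting from its extended form so that the E isomer is expected to prevail, a geometry that is erased in step 4.

**Step 4**
Reactants: 9 methyl (2E)-3-methoxy-7-methyl-2-(3-methylbut-2-en-1-yl)octa-2,6-dienoate
Product: 11 {[(3Z)-1,3-dimethoxy-7-methyl-2-(3-methylbut-2-en-1-yl)octa-1,3,6-trien-1-yl]oxy}trimethylsilane, via lithium dienolate 10 (not isolated)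
Conditions: LiN(i-Pr)2, THF, −78 °C; Me3SiCl, −78 → 0 °C; pentane, filtration under argon, used crude
Reagents that add atoms: chlorotrimethylsilane C[Si](C)(C)Cl
Why: Vinylogous (γ) deprotonation of a β-alkoxy enoate and O-silylation of the ester dienolate, the standard entry to 1-alkoxy-1-silyloxy dienes (vinylketene acetals), with allylic strain placing the side-chain CH2 anti to the diene backbone (3Z), the geometry a Diels–Alder reaction needs.

**Step 5**
Reactants: 12 2-chloro-1,1-dimethoxyethane; 13 N-methoxy-N-methylbenzamide
Product: 16 3-methoxy-1-phenylprop-2-yn-1-one, via lithium methoxyacetylide 14 (not isolated), via tetrahedral lithium adduct 15 (not isolated)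
Conditions: LiNEt2 (3.1 equiv), THF, 0 °C → rt; 13, −78 → −20 °C; inverse quench into cold aq NaHSO4/Et2O; used at once as a solution
Reagents that add atoms: none
Why: Twofold elimination (HCl, MeOH) and deprotonation of the chloroacetal give the alkoxyacetylide, and the Weinreb ketone synthesis holds the acylation at the chelated tetrahedral adduct so that the ynone is set free only on quench.

**Step 6**
Reactants: 11 {[(3Z)-1,3-dimethoxy-7-methyl-2-(3-methylbut-2-en-1-yl)octa-1,3,6-trien-1-yl]oxy}trimethylsilane; 16 3-methoxy-1-phenylprop-2-yn-1-one
Product: 19 [2-hydroxy-4,6-dimethoxy-3,5-bis(3-methylbut-2-en-1-yl)phenyl](phenyl)methanone, via cycloadduct 17 (not isolated), via aryl silyl ether 18 (not isolated)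
Conditions: 11 (1.5 equiv), toluene, rt → 80 °C, argon; then 0.5 M HCl, THF, 0 °C
Reagents that add atoms: none
Why: Proposed new method: the electron-rich vinylketene acetal 11 and the push–pull alkyne 16 should combine in a polar, asynchronous [4+2] cycloaddition (in the limit a vinylogous Mukaiyama–Michael attack of the diene terminus on the methoxy-bearing alkyne carbon, then collapse of the allenolate onto the silyloxycarbenium carbon), after which ketal 17 loses methanol to the aryl silyl ether 18 and dilute acid cleaves this to the phenol. The closest known reaction type is the Diels–Alder/aromatization of 1-alkoxy-1-silyloxy dienes with acetylenic ketones and esters to salicylate-type phenols; what is not established is a dienophile that carries an alkoxy donor on its β-carbon. The benzene ring is closed by an intermolecular [4+2] cycloaddition that forms the bonds C5–C6 and C1–C2 (target numbering) and is aromatized by 1,4-elimination across C2 and C5. The product has no stereocentre, and the two sp3 centres of 17 are erased on aromatization. The step needs regioselectivity, which the matched polarization secures (largest HOMO coefficient at the prenyl-bearing diene terminus, largest LUMO coefficient at the methoxy-bearing alkyne carbon, so that the acetal carbon bonds to the benzoyl-bearing carbon), and [4+2] instead of [3+3] closure, which the absence of a Lewis acid secures by leaving the ketone carbonyl unactivated. Hydrolytic work-up cleaves the Si–O bond and not the aryl methyl ethers, so C2 should emerge as the free, ketone-chelated OH while C4 and C6 keep their methyl ethers.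

**Compound list**

1 | 2-methylbut-3-en-2-ol | CC(C)(O)C=C | starting material
2 | trimethyl orthoacetate | CC(OC)(OC)OC | starting material
3 | 3-(1,1-dimethoxyethoxy)-3-methylbut-1-ene (mixed orthoester) | CC(OC)(OC)OC(C)(C)C=C | intermediate
4 | 3-[(1-methoxyethenyl)oxy]-3-methylbut-1-ene (ketene acetal) | COC(=C)OC(C)(C)C=C | intermediate
5 | methyl 5-methylhex-4-enoate | COC(=O)CCC=C(C)C | intermediate
6 | sodium (2Z)-1-methoxy-7-methyl-2-(3-methylbut-2-en-1-yl)-1-oxoocta-2,6-dien-3-olate (sodium enolate of 7, chelated form) | [Na+].COC(=O)/C(CC=C(C)C)=C(\[O-])CCC=C(C)C | intermediate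
7 | methyl 7-methyl-2-(3-methylbut-2-en-1-yl)-3-oxooct-6-enoate (racemic) | COC(=O)C(CC=C(C)C)C(=O)CCC=C(C)C | intermediate
8 | potassium (2E)-1-methoxy-7-methyl-2-(3-methylbut-2-en-1-yl)-1-oxoocta-2,6-dien-3-olate (potassium enolate of 7, extended solvent-separated form) | [K+].COC(=O)/C(CC=C(C)C)=C(/[O-])CCC=C(C)C | intermediate
9 | methyl (2E)-3-methoxy-7-methyl-2-(3-methylbut-2-en-1-yl)octa-2,6-dienoate | COC(=O)/C(CC=C(C)C)=C(/OC)CCC=C(C)C | intermediate
10 | lithium (3Z)-1,3-dimethoxy-7-methyl-2-(3-methylbut-2-en-1-yl)octa-1,3,6-trien-1-olate (lithium dienolate of 9; C1=C2 geometry open) | [Li+].COC([O-])=C(CC=C(C)C)/C(OC)=C/CC=C(C)C | intermediate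
11 | {[(3Z)-1,3-dimethoxy-7-methyl-2-(3-methylbut-2-en-1-yl)octa-1,3,6-trien-1-yl]oxy}trimethylsilane (C1=C2 geometry open) | COC(O[Si](C)(C)C)=C(CC=C(C)C)/C(OC)=C/CC=C(C)C | intermediate
12 | 2-chloro-1,1-dimethoxyethane | COC(CCl)OC | starting material
13 | N-methoxy-N-methylbenzamide | CON(C)C(=O)c1ccccc1 | starting material
14 | lithium methoxyacetylide (methoxyethynyllithium) | [Li]C#COC | intermediate
15 | lithium 3-methoxy-1-[methoxy(methyl)amino]-1-phenylprop-2-yn-1-olate (tetrahedral adduct) | [Li+].COC#CC([O-])(N(C)OC)c1ccccc1 | intermediate
16 | 3-methoxy-1-phenylprop-2-yn-1-one | COC#CC(=O)c1ccccc1 | intermediate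
17 | [2,4,6-trimethoxy-3,5-bis(3-methylbut-2-en-1-yl)-6-(trimethylsilyloxy)cyclohexa-1,4-dien-1-yl](phenyl)methanone (diastereomer mixture) | COC1=C(C(=O)c2ccccc2)C(OC)(O[Si](C)(C)C)C(CC=C(C)C)=C(OC)C1CC=C(C)C | intermediate
18 | [4,6-dimethoxy-3,5-bis(3-methylbut-2-en-1-yl)-2-(trimethylsilyloxy)phenyl](phenyl)methanone | COc1c(CC=C(C)C)c(O[Si](C)(C)C)c(C(=O)c2ccccc2)c(OC)c1CC=C(C)C | intermediate
19 | [2-hydroxy-4,6-dimethoxy-3,5-bis(3-methylbut-2-en-1-yl)phenyl](phenyl)methanone | COc1c(CC=C(C)C)c(O)c(C(=O)c2ccccc2)c(OC)c1CC=C(C)C | target

**Step count and risk**

Total steps: 6. Longest linear sequence: 5 (steps 1, 2, 3, 4, 6); step 5 is the one-step side branch.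

Steps most likely to fail:

1. Step 6 (Proposed new method). The cycloaddition may be too slow, because the methoxy donor raises the LUMO of the alkyne and both diene termini are substituted. Thermal desilylation of the diene or oligomerization of the ynone could then overtake ring formation. Fallback by known chemistry, setting out from 1 and coming back at 19: commercial (2,4,6-trihydroxyphenyl)(phenyl)methanone is C-prenylated twice with 1 (BF3·OEt2, dioxane, rt; electrophilic prenylation of an acylphloroglucinol) to give [2,4,6-trihydroxy-3,5-bis(3-methylbut-2-en-1-yl)phenyl](phenyl)methanone F1. Me2SO4 (2 equiv), K2CO3, acetone, reflux should then methylate the 4-OH and one of the two equivalent ortho OH groups. The remaining OH is locked in the hydrogen bond to the ketone and should stay free, which gives 19.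

2. Step 5. Conjugate addition of the liberated N,O-dimethylhydroxylamine or of water to the push–pull ynone during the quench, and oligomerization on concentration, may consume the product. Fallback, setting out from 14 (generated as in step 5) and coming back at 16: addition of 14 to benzaldehyde (THF, −78 °C, neutral work-up) gives 3-methoxy-1-phenylprop-2-yn-1-ol F2 (racemic). Oxidation with MnO2 (CH2Cl2, rt) under neutral, amine-free conditions then gives 16 as a filtered solution for direct use.

3. Step 3. C-methylation may compete with O-methylation, and a Z enol ether may resist γ-deprotonation in step 4.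

**Further compounds**

F1 | step 6 | [2,4,6-trihydroxy-3,5-bis(3-methylbut-2-en-1-yl)phenyl](phenyl)methanone | CC(C)=CCc1c(O)c(CC=C(C)C)c(O)c(C(=O)c2ccccc2)c1O
F2 | step 5 | 3-methoxy-1-phenylprop-2-yn-1-ol (racemic) | COC#CC(O)c1ccccc1
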